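(The runs stem from a simulated flask on assumed constants; the scatter is artificial.)

You call the uncatalysed route too slow to matter and ask for a quick number on Friday's and Wednesday's flasks, but at 10.0 h the alder run holds 30.4% of the substrate as uncatalysed product, so I keep that route in.

in all of them: substrate 1.6 M; free catalyst 62 mM; second catalyst 3.2 mM
- maple: coupling partner 1.3 M; run made earlier
- alder: coupling partner 2.4 M; run made earlier
- Friday's: coupling partner 1.10 M; time 10 h
- Wednesday's: coupling partner 2.20 M; time 10 h

| run | time / h | side product / % | intermediate / % | target / % | substrate / % | uncatalysed product / % |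
|---|---|---|---|---|---|---|
| maple | 0.833 | 8.2 | 16.2 | 0.6 | 67.5 | 5.9 |
| maple | 1.33 | 17.4 | 19.2 | 2.4 | 52.2 | 11.0 |
| maple | 2.00 | 28.3 | 22.9 | 3.9 | 34.1 | 11.5 |
| maple | 4.00 | 43.7 | 21.7 | 4.9 | 10.9 | 18.8 |
| maple | 6.00 | 49.1 | 22.0 | 10.2 | 3.5 | 18.6 |
| maple | 10.0 | 50.2 | 17.1 | 14.4 | 0 | 19.5 |
| alder | 0.667 | 7.4 | 12.0 | 1.6 | 68.4 | 11.0 |
| alder | 2.00 | 25.7 | 19.5 | 5.4 | 29.9 | 23.4 |
| alder | 4.00 | 33.3 | 17.3 | 10.3 | 8.7 | 28.9 |
| alder | 5.00 | 36.3 | 14.7 | 11.9 | 6.0 | 31.2 |
| alder | 8.00 | 39.1 | 10.2 | 17.1 | 0.1 | 32.7 |
| alder | 10.0 | 40.6 | 7.2 | 22.1 | 0.7 | 30.4 |

(standard deviation of a reading: 1 percentage point)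

- a species is counted by the substrate in it: one side product counts as two
- what was read earlier has a scatter of 1 percentage point, one standard deviation

- which of these there is most of at the end, counted by the substrate in it, Friday's (side product / uncatalysed product / target / intermediate)
- which of these there is most of at the end, counted by the substrate in it, Wednesday's (side product / uncatalysed product / target / intermediate)
- amount of the one of these that there is most of at the end, in percent of the substrate charged, Friday's
- amount of the one of these that there is most of at the end, in percent of the substrate charged, Wednesday's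

I take it that substrate enters by two routes, each first order in it: one through free catalyst to intermediate, one with coupling partner. The substrate concentration then cancels from their ratio, and c(coupling partner)/c(free catalyst) remains, as a reactivity ratio turns a feed ratio into a composition. I count the catalysed share as intermediate plus target plus half the side product, assuming one substrate in each side product came through the catalyst. Uncatalysed product over that share is the branch ratio, 0.345 at the end of the maple run and 0.613 in the alder run. Dividing each by the charged concentration ratio gives 0.0164 and 0.0158. Their mean, 0.0161, is my split constant g, a selectivity factor: the branch ratio per unit of charged c(coupling partner)/c(free catalyst).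

Intermediate plus target reads 31.5% and 29.3% in those runs, so I carry the mean, 30.4%. Substrate reads 0% at the end of the maple run and 0.7% at the end of the alder run, so I count it as nil, and the balance gives the catalysed share as the charge plus that mean, over two plus the branch ratio. Side product is twice the excess of this share over the mean. Friday's branch ratio is 0.286, so I commit to 53.3% side product, with uncatalysed product at 16.3%. Wednesday's branch ratio is 0.572, so I commit to 40.6% side product, with uncatalysed product at 29.0%.

The forecast gives side product at 52.5% for Friday's and side product at 42% for Wednesday's: “Side product is largest in both”.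

Friday's flask ends with side product at 53.4%. Wednesday's flask ends with side product at 40.7%.

    substrate + intermediate → side product (k = 0.00910 M⁻¹ min⁻¹)
    substrate + free catalyst → free catalyst + intermediate (k = 0.0800 M⁻¹ min⁻¹)
    substrate + coupling partner → uncatalysed product (k = 0.00150 M⁻¹ min⁻¹)
    coupling partner + second catalyst + intermediate → second catalyst + target (k = 0.420 M⁻² min⁻¹)

Read on these ends, g is 0.0159 on Friday's and 0.0162 on Wednesday's. On Friday's, with the charges as they stand, the uncatalysed step alone gives substrate a half-life of 7.0 h, against 2.33 h for the catalysed step. On Wednesday's, with the charges as they stand, the uncatalysed figure is 3.50 h, against 2.33 h for the catalysed step. For the neighbour, Wednesday's with 0.25 M free catalyst, g gives a branch ratio of 0.142, and that flask ends at 0.155.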